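## Analysis of the target

Target 28 is a daucane-type diester built on a cis-fused bicyclo[5.3.0]decene. Ring carbons are numbered C1 (acetoxy CH), C2 (CH2), C3 (methyl-bearing quaternary carbon), C4 (CHOH), C5 (CH2), C6 (methyl-bearing alkene carbon), C7 (alkene CH), C8 (aroyloxy CH), C9 (fusion CH) and C10 (isopropyl carbinol). Five-membered ring A is C1, C2, C3, C9, C10, and seven-membered ring B is C3 to C9 with the trisubstituted C6=C7 alkene. There are six stereocentres, (1S,3S,4S,8S,9R,10R) in this numbering, and quaternary C3 is bonded to two of them (C4 and C9). The C3 methyl, H9, the C4 hydroxyl, the C10 hydroxyl and the C1 acetoxy group lie on one face (the convex face of the cis-fused bicycle); the C8 aroyloxy group and the C10 isopropyl group lie on the other. Sensitive groups are the allylic 4-hydroxybenzoate at C8 (ionisable, and β to C10), the secondary acetate beside a free tertiary alcohol, and the free phenol. The main difficulties are the quaternary centre inside a seven-membered ring, four ring oxygens in three different states, and the lability of C9 whenever C8 or C10 is a carbonyl. The strategy rests on one feature: C3 is bonded to C9, and C9 sits beside oxygenated C8. The C3–C9 bond can therefore be made by a 1,2-shift of C3 from a C8 carbinol, which traces ring A and ring B back to the two six-membered rings of a decalin with a C3–C8 fusion bond, i.e. a Robinson annulation product.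

## Retrosynthetic reasoning

28 to 26. The two silyl ethers (C4 and phenol) are removed last from 27, and the acetate is placed on diol 26, where the secondary C1 hydroxyl is the only acylable one. No protecting-group exchange is then needed at the end.

26 to 25. Both C–O bonds at C1 and C10 are cut together (syn-dihydroxylation of the C1=C10 alkene). This gives the cis-diol in one operation from the convex face. Adding an isopropyl nucleophile to a C10 ketone was not chosen, because it would also enter from the convex face and put the hydroxyl on the wrong side.

25 to 21. The C10–isopropyl bond is cut (cross-coupling of enol triflate 24), which leads to ketone 23, alcohol 22 and its silyl ether 21. The C10 oxygen is thus only a temporary handle, and its configuration does not matter.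

21 to 17 and 20. The ester C–O bond at C8 is cut. Acid 20 is the silyl-protected form of 4-hydroxybenzoic acid 18. Acylating at this point lets the aroyl group also protect C8 during the ring A work.

17 to 14. The C8 carbinol comes from enone 16 by 1,2-reduction, and the C6=C7 alkene comes from ketone 14 by dehydrogenation through enol ether 15. The C8 ketone is therefore the source of both the alkene and the C8 stereocentre.

14 to 13 (key disconnection). The C3–C9 bond is cut and C3 is reconnected to C8. This turns the hydroazulenone into trans-decalin hydroxy mesylate 13. The forward step must move the fusion bond, and only that bond, from C8 to C9 with inversion at C9; that contracts one six-membered ring to ring A, expands the other to ring B and creates the cis fusion. No other bond set gives both rings and the C9 stereocentre in one stereospecific event from so accessible a precursor.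

13 to 9. The mesylate comes from cis-diol 12, the diol from alkene 11 by syn-dihydroxylation anti to the angular methyl, and 11 from enone 9 through allylic alcohol 10. All three ring oxygens on C8, C9 and C10 grow out of the enone of the annulation product.

9 to 1, 2 and 4. The C4 silyl ether comes from alcohol 8 and enedione 7. Enedione 7 is opened at C8=C9 (aldol condensation through ketol 6) and at C2–C3 (conjugate addition) to give triketone 5, dione 3 and enone 4. Dione 3 is the C-methylation product of 1 with 2. The angular methyl, the C4 oxygen and the ring B methyl are thus bought with the annulation; the C6 stereocentre that comes with it is temporary.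

## Alternatives that were turned down

Alternative 1: Type 2 carbonyl-ene closure of ring B. The C4–C5 bond is cut. In the forward step a cyclopentane keto aldehyde A1 (ring A complete with its diol as an acetonide, the C4 aldehyde on C3, a 2-methylallyl ketone on C9) is activated at the aldehyde by an aluminium Lewis acid. The terminal alkene carbon C5 attacks C4 with transfer of a methyl hydrogen, giving hydroazulenone A2 with the C4 hydroxyl and an exocyclic methylene at C6.
- For: ring A and its four stereocentres are finished before the ring closure, so no late site-selective dihydroxylation is needed. The C8 ketone and the C6 methylene of A2 are one isomerisation away from the C6=C7 enone. On end-game length this route is stronger than the chosen one.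
- Against: the C4 configuration is set in a flexible seven-membered ene transition state at a neopentyl aldehyde, with no rigid element to steer it. A1 is a 1,4-keto aldehyde with an enolisable C7 and a C9–H β to an acetonide oxygen, so aldol closure of C7 onto C4 and β-elimination compete. A1 itself (four contiguous stereocentres on a cyclopentane, one quaternary) has no short source.
- Comparison: the chosen strategy takes C3, C4 and C9 from a Robinson product and a stereospecific shift, and pays for this with a longer ring A sequence.

Alternative 2: Samarium pinacol closure of ring A. The C1–C10 bond is cut. In the forward step cycloheptene keto aldehyde A3 (CH2CHO on C3, isobutyryl on C9, the two arms cis) is reduced by divalent samarium. The two carbonyl carbons couple to give ring A cis-diol A4.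
- For: ring A and both carbinol centres are made in one step, and a chelated pinacol coupling gives the cis-diol by its nature. The enol triflate, cross-coupling and dihydroxylation steps disappear, so this route is stronger on late-stage step economy.
- Against: A3 already contains the hard part (the seven-membered ring with C3, C4, C8 and C9 set), and this disconnection says nothing about making it. The ketyl of a hindered isopropyl ketone sits β to the allylic C8 alkoxy group and can expel it. Which face of the ring the diol takes relative to H9 depends on a flexible transition state, and C9 is epimerisable in A3.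
- Comparison: the chosen strategy offers a stereospecific answer for exactly the C3/C9 relationship that A3 takes for granted.

Alternative 3: Tethered oxyallyl (4+3) cycloaddition. The C3–C9 and C5–C6 bonds are cut together. In the forward step tertiary α-chloro ketone A5, tethered through C2, C1 and C10 to a 2-silyloxy diene, is ionised with base to the C3–C4–C5 oxyallyl cation. The cation adds across the diene termini to give hydroazulenone A6 with a C7=C8 silyl enol ether.
- For: both rings and the quaternary centre form in one step, the ring A diol is in place, and the enol ether is a latent C6=C7 enone. On paper this is the shortest route and the largest gain in complexity per step.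
- Against: the cis fusion and its relation to the preset C1/C10 centres depend on the compact-versus-extended preference of a crowded intramolecular cycloaddition (a fully substituted oxyallyl terminus, a diene terminus next to a quaternary carbon). Ionisation of the tertiary chloride competes with elimination and Favorskii pathways. The silyloxy diene is acid-labile, and C4 arrives as a ketone that still needs a selective reduction.
- Comparison: the chosen 1,2-shift sets C9 by inversion and keeps C3 by retention, so its stereochemical outcome does not rest on a selectivity; the price is a longer end-game.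

Key step: step 10

Remark on numbering: the target locants C1 to C10 are used for every bicyclic intermediate, decalins included (fusion bond C3–C8 in the decalins, C3–C9 in the hydroazulenes).

Assumption: the conjugate addition of step 2 is not expected to be face-selective. The isomer with the two methyl groups cis (5) is the one carried on, and the stereocentre concerned (C6) is erased in step 11.

## Route

Step 1
Reactants: 1 5-methylcyclohexane-1,3-dione; 2 iodomethane
Product: 3 2,5-dimethylcyclohexane-1,3-dione
Conditions: NaOH, H2O/dioxane, MeI, 65 °C; then aq. HCl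
Reagents that add atoms: none
Why: C-alkylation of the doubly stabilised dione enolate at the carbon between the carbonyls (the standard 2-methylation of cyclohexane-1,3-diones); any enol ether from O-methylation is hydrolysed back to 1 on acidic work-up; the new centre is enolisable and of no stereochemical consequence.

Step 2
Reactants: 3 2,5-dimethylcyclohexane-1,3-dione; 4 but-3-en-2-one
Product: 5 cis-2,5-dimethyl-2-(3-oxobutyl)cyclohexane-1,3-dione
Conditions: Et3N (cat.), MeCN, rt; separation of the cis isomer
Reagents that add atoms: none
Why: Michael addition of the dione to the enone forms the C2–C3 bond and the quaternary carbon (C3); the remote ring methyl gives little facial bias, so both relative configurations are expected and the cis-dimethyl isomer is separated; the centre in question (C6) is erased in step 11.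

Step 3
Reactants: 5 cis-triketone
Product: 7 (3S,8aS)-3,8a-dimethyl-3,4,8,8a-tetrahydronaphthalene-1,6(2H,7H)-dione, via cis-fused aldol ketol 6 (not isolated)
Conditions: L-proline (cat.), DMSO, rt
Reagents that add atoms: none
Why: Hajos–Parrish–Eder–Sauer–Wiechert reaction: the proline enamine of the side-chain ketone adds to one of the two enantiotopic ring carbonyls of the achiral triketone (forming C8–C9) and ketol 6 dehydrates in the same flask; L-proline should give the S quaternary centre as in the parent Wieland–Miescher series, which fixes the absolute configuration of C3 and so of the whole route; enantiomeric purity can be raised by recrystallisation.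

Step 4
Reactants: 7 bicyclic enedione
Product: 8 (4aS)-5-hydroxy-4a,7-dimethyl-4,4a,5,6,7,8-hexahydronaphthalen-2(3H)-one (5-OH and 7-methyl cis to the 4a-methyl)
Conditions: NaBH4 (0.3 equiv), EtOH, −10 °C
Reagents that add atoms: none
Why: Chemoselective borohydride reduction of the saturated ketone beside the less electrophilic enone, as known for Wieland–Miescher ketone; hydride adds to C4 anti to the adjacent axial angular methyl and gives the equatorial alcohol cis to that methyl, which is the C4 configuration of the target.

Step 5
Reactants: 8 hydroxy enone
Product: 9 C4 tert-butyldimethylsilyl ether of 8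
Conditions: TBSCl, imidazole, DMAP (cat.), DMF, 40 °C
Reagents that add atoms: tert-butyldimethylsilyl chloride, CC(C)(C)[Si](C)(C)Cl
Why: Silylation of the hindered neopentyl secondary alcohol, slow but routine in this series; this ether has to last to the final step.

Step 6
Reactants: 9 silyloxy enone
Product: 10 allylic alcohol (C8=C9 alkene; C10 hydroxyl cis to the C3 methyl)
Conditions: NaBH4, CeCl3·7H2O, MeOH, −78 to 0 °C
Reagents that add atoms: none
Why: Luche 1,2-reduction; axial hydride delivery on the face away from the angular methyl should give the pseudo-equatorial allylic alcohol cis to the C3 methyl, the usual result for octalenones of this type; this centre is temporary.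

Step 7
Reactants: 10 allylic alcohol
Product: 11 C10 triethylsilyl ether of 10
Conditions: TESCl, imidazole, CH2Cl2, 0 °C to rt
Reagents that add atoms: chlorotriethylsilane, CC[Si](Cl)(CC)CC
Why: Silylation with a group that can later be removed beside the tert-butyldimethylsilyl ether; the allylic silyloxy group also reinforces the facial bias of the next step.

Step 8
Reactants: 11 bis-silyl ether
Product: 12 trans-decalin-8,9-diol (C8 and C9 hydroxyls cis to each other and trans to the C3 methyl)
Conditions: OsO4 (cat.), NMO, acetone/H2O, rt
Reagents that add atoms: osmium tetroxide (oxygen carrier), O=[Os](=O)(=O)=O; N-methylmorpholine N-oxide, C[N+]1([O-])CCOCC1; water, O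
Why: Upjohn syn-dihydroxylation; osmium should add anti to the axial angular methyl and anti to the allylic silyloxy group, which lie on the same face, so the product is the trans-fused decalin with an axial tertiary C8 hydroxyl and an equatorial C9 hydroxyl.

Step 9
Reactants: 12 diol
Product: 13 C9 methanesulfonate of 12 (rearrangement precursor)
Conditions: MsCl, Et3N, CH2Cl2, 0 °C
Reagents that add atoms: methanesulfonyl chloride, CS(=O)(=O)Cl
Why: Sulfonylation discriminates by substitution: the secondary C9 hydroxyl reacts and the tertiary C8 hydroxyl stays free; the amine base does not trigger the rearrangement at this temperature.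

Step 10
Reactants: 13 hydroxy mesylate
Product: 14 cis-fused hydroazulen-8-one (H9 cis to the C3 methyl)
Conditions: KOt-Bu (1.0 equiv), t-BuOH/THF, 0 °C to rt
Reagents that add atoms: none
Why: Deprotonation of the tertiary C8 hydroxyl gives an alkoxide that pushes the C8–C3 fusion bond onto C9 as the mesylate leaves, a concerted semipinacol 1,2-alkyl shift that forms C3–C9 and the C8 ketone. The closest known reaction type is the base-induced rearrangement of a cyclic cis-1,2-diol monosulfonate, the classical decalin-to-hydroazulenone conversion. Neither ring is closed by a cyclisation: ring A (five-membered) arises by contraction of the mesylate-bearing six-membered ring and ring B (seven-membered) by expansion of the other, both through the one shift. The single new stereocentre, C9, is set by inversion because C3 enters anti to the leaving group, while C3 migrates with retention, so the trans-decalin geometry becomes the cis relation of the C3 methyl and H9. The step needs the fusion bond to migrate rather than C7, and needs no epoxide formation or elimination; the rigid trans-decalin secures this, since the equatorial C9–O bond is antiperiplanar to the C8–C3 bond, gauche to C8–C7, cis to the C8 oxygen and without an antiperiplanar hydrogen. One equivalent of base is used and is consumed, so the product, a β-silyloxy ketone with an epimerisable C9–H, is not left in a basic medium.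

Step 11
Reactants: 14 hydroazulenone
Product: 16 hydroazul-6-en-8-one (C6=C7 enone), via C7=C8 trimethylsilyl enol ether 15 (not isolated)
Conditions: LiN(i-Pr)2, TMSCl, THF, −78 °C; then Pd(OAc)2 (1.1 equiv), MeCN, rt
Reagents that add atoms: none
Why: Saegusa–Ito dehydrogenation: kinetic deprotonation at the unhindered C7 methylene (not at the hindered C9 methine) with silyl trapping gives 15, and its palladium enolate undergoes β-hydride elimination of H6 to the conjugated enone; the C6 stereocentre is erased here and C9 is never enolised.

Step 12
Reactants: 16 enone
Product: 17 C8 allylic alcohol (hydroxyl trans to H9)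
Conditions: NaBH4, CeCl3·7H2O, MeOH, −78 °C
Reagents that add atoms: none
Why: Luche 1,2-reduction; hydride is expected on the convex face of the cis-fused bicycle (the face of H9), which places the C8 hydroxyl on the opposite face as in the target; this is the least secure stereochemical call of the route (see the end).

Step 13
Reactants: 18 4-hydroxybenzoic acid
Product: 20 4-(tert-butyldimethylsilyloxy)benzoic acid, via tert-butyldimethylsilyl 4-(tert-butyldimethylsilyloxy)benzoate 19 (not isolated)
Conditions: TBSCl (2.2 equiv), imidazole, DMF, rt; then AcOH/THF/H2O, rt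
Reagents that add atoms: tert-butyldimethylsilyl chloride, CC(C)(C)[Si](C)(C)Cl
Why: Exhaustive silylation followed by selective hydrolysis of the far more labile silyl ester leaves the phenol protected and the acid free.

Step 14
Reactants: 17 C8 allylic alcohol; 20 4-(tert-butyldimethylsilyloxy)benzoic acid
Product: 21 C8 4-(tert-butyldimethylsilyloxy)benzoate of 17
Conditions: DCC, DMAP, CH2Cl2, rt
Reagents that add atoms: none
Why: Steglich esterification of the hindered secondary allylic alcohol; the reaction takes place at oxygen with retention at C8, and the aroyl group then also protects C8.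

Step 15
Reactants: 21 ester
Product: 22 C10 alcohol (triethylsilyl group removed)
Conditions: PPTS (cat.), MeOH/CH2Cl2, 0 °C to rt
Reagents that add atoms: none
Why: Mild acid-catalysed methanolysis removes the secondary triethylsilyl ether much faster than the hindered secondary tert-butyldimethylsilyl ether or the acid-robust aryl silyl ether.

Step 16
Reactants: 22 C10 alcohol
Product: 23 C10 ketone
Conditions: Dess–Martin periodinane, CH2Cl2, 0 °C to rt
Reagents that add atoms: none
Why: Dess–Martin oxidation under non-enolising conditions; the product is a β-acyloxy ketone with its α-hydrogen at C9, so base and long contact with silica are avoided.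

Step 17
Reactants: 23 C10 ketone
Product: 24 C1=C10 enol triflate
Conditions: KN(SiMe3)2, THF, −78 °C (ketone added to base); 2-[N,N-bis(trifluoromethylsulfonyl)amino]-5-chloropyridine, −78 °C
Reagents that add atoms: 2-[N,N-bis(trifluoromethylsulfonyl)amino]-5-chloropyridine, Clc1ccc(nc1)N(S(=O)(=O)C(F)(F)F)S(=O)(=O)C(F)(F)F
Why: Kinetic deprotonation with a bulky amide base should occur at the C1 methylene rather than the hindered C9 methine, and O-sulfonylation of that enolate at low temperature gives the enol triflate; inverse addition suppresses enolate equilibration toward C9, which would expel the C8 aroyloxy group; the ester has no α-hydrogen.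

Step 18
Reactants: 24 enol triflate
Product: 25 10-isopropyl C1=C10 alkene
Conditions: i-PrZnBr, Pd(dppf)Cl2 (5 mol %), THF, rt to 40 °C
Reagents that add atoms: isopropylzinc bromide, CC(C)[Zn]Br
Why: Negishi coupling of an alkenyl triflate with a secondary alkylzinc halide; the wide-bite-angle diphosphine favours reductive elimination over β-hydride elimination so the branched group is kept, and oxidative addition to the triflate should be much faster than ionisation of the hindered allylic ester by zerovalent palladium.

Step 19
Reactants: 25 diene ester
Product: 26 C1,C10 cis-diol (both hydroxyls on the face of H9 and the C3 methyl)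
Conditions: OsO4 (cat.), NMO, acetone/H2O, rt
Reagents that add atoms: osmium tetroxide (oxygen carrier), O=[Os](=O)(=O)=O; N-methylmorpholine N-oxide, C[N+]1([O-])CCOCC1; water, O
Why: Upjohn syn-dihydroxylation; the ring A alkene is the more electron-rich one because the ring B alkene carries an allylic ester (the same bias lets osmylation pick the remote alkene in allylic esters of polyenes), and the concave face of ring A is shielded by ring B and the C8 aroyloxy group, so osmium should add on the convex face and set C1 and C10 together.

Step 20
Reactants: 26 diol
Product: 27 C1 acetate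
Conditions: Ac2O, DMAP (cat.), pyridine, CH2Cl2, 0 °C to rt
Reagents that add atoms: acetic anhydride, CC(=O)OC(C)=O
Why: Acylation distinguishes the secondary C1 hydroxyl from the tertiary C10 hydroxyl, which does not react under these conditions.

Step 21
Reactants: 27 bis-silyl ether
Product: 28 target
Conditions: HF·pyridine, pyridine, THF, 0 °C to rt
Reagents that add atoms: none
Why: Fluoride-mediated cleavage of both remaining silyl ethers (C4 alkyl and aryl) under buffered, mildly acidic conditions that leave the acetate, the allylic ester and the tertiary alcohol untouched and avoid base-induced acyl migration.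

## Compound list

1 | 5-methylcyclohexane-1,3-dione | CC1CC(=O)CC(=O)C1 | starting material
2 | iodomethane | CI | starting material
3 | 2,5-dimethylcyclohexane-1,3-dione | CC1CC(=O)C(C)C(=O)C1 | intermediate
4 | but-3-en-2-one | CC(=O)C=C | starting material
5 | cis-2,5-dimethyl-2-(3-oxobutyl)cyclohexane-1,3-dione (the two methyls cis; achiral) | CC(=O)CC[C@]1(C)C(=O)C[C@@H](C)CC1=O | intermediate
6 | 4a-hydroxy-3,8a-dimethyloctahydronaphthalene-1,6(2H,5H)-dione (cis-fused aldol ketol; 4a-OH cis to the 8a-methyl) | C1C[C@]2(C)C(=O)C[C@@H](C)C[C@]2(O)CC1=O | intermediate
7 | (3S,8aS)-3,8a-dimethyl-3,4,8,8a-tetrahydronaphthalene-1,6(2H,7H)-dione (methyls cis) | C1C[C@]2(C)C(=O)C[C@@H](C)CC2=CC1=O | intermediate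
8 | (4aS)-5-hydroxy-4a,7-dimethyl-4,4a,5,6,7,8-hexahydronaphthalen-2(3H)-one (5-OH and 7-methyl cis to the 4a-methyl) | C1C[C@]2(C)[C@@H](O)C[C@@H](C)CC2=CC1=O | intermediate
9 | C4 tert-butyldimethylsilyl ether of 8 | C1C[C@]2(C)[C@@H](O[Si](C)(C)C(C)(C)C)C[C@@H](C)CC2=CC1=O | intermediate
10 | octalin allylic alcohol (C8=C9; C10 OH, C4 OTBS and C6 methyl all cis to the C3 methyl) | C1C[C@]2(C)[C@@H](O[Si](C)(C)C(C)(C)C)C[C@@H](C)CC2=C[C@H]1O | intermediate
11 | C10 triethylsilyl ether of 10 | C1C[C@]2(C)[C@@H](O[Si](C)(C)C(C)(C)C)C[C@@H](C)CC2=C[C@H]1O[Si](CC)(CC)CC | intermediate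
12 | trans-decalin-8,9-diol (C8 tertiary OH and C9 OH trans to the C3 methyl; C4 OTBS, C6 methyl and C10 OTES cis to it) | C1C[C@]2(C)[C@@H](O[Si](C)(C)C(C)(C)C)C[C@@H](C)C[C@@]2(O)[C@H](O)[C@H]1O[Si](CC)(CC)CC | intermediate
13 | C9 methanesulfonate of 12 (trans-decalin hydroxy mesylate) | C1C[C@]2(C)[C@@H](O[Si](C)(C)C(C)(C)C)C[C@@H](C)C[C@@]2(O)[C@H](OS(C)(=O)=O)[C@H]1O[Si](CC)(CC)CC | intermediate
14 | cis-fused hydroazulen-8-one (3,6-dimethylbicyclo[5.3.0]decan-8-one skeleton; H9, C4 OTBS, C6 methyl and C10 OTES on the face of the C3 methyl) | C1C[C@]2(C)[C@@H](O[Si](C)(C)C(C)(C)C)C[C@@H](C)CC(=O)[C@@H]2[C@H]1O[Si](CC)(CC)CC | intermediate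
15 | C7=C8 trimethylsilyl enol ether of 14 | C1C[C@]2(C)[C@@H](O[Si](C)(C)C(C)(C)C)C[C@@H](C)C=C(O[Si](C)(C)C)[C@@H]2[C@H]1O[Si](CC)(CC)CC | intermediate
16 | hydroazul-6-en-8-one (C6=C7 enone; C4 OTBS, C10 OTES) | C1C[C@]2(C)[C@@H](O[Si](C)(C)C(C)(C)C)CC(C)=CC(=O)[C@@H]2[C@H]1O[Si](CC)(CC)CC | intermediate
17 | C8 allylic alcohol (C8 OH trans to H9 and to the C3 methyl) | C1C[C@]2(C)[C@@H](O[Si](C)(C)C(C)(C)C)CC(C)=C[C@H](O)[C@@H]2[C@H]1O[Si](CC)(CC)CC | intermediate
18 | 4-hydroxybenzoic acid | OC(=O)c1ccc(O)cc1 | starting material
19 | tert-butyldimethylsilyl 4-(tert-butyldimethylsilyloxy)benzoate | CC(C)(C)[Si](C)(C)OC(=O)c1ccc(O[Si](C)(C)C(C)(C)C)cc1 | intermediate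
20 | 4-(tert-butyldimethylsilyloxy)benzoic acid | OC(=O)c1ccc(O[Si](C)(C)C(C)(C)C)cc1 | intermediate
21 | C8 4-(tert-butyldimethylsilyloxy)benzoate of 17 | C1C[C@]2(C)[C@@H](O[Si](C)(C)C(C)(C)C)CC(C)=C[C@H](OC(=O)c3ccc(O[Si](C)(C)C(C)(C)C)cc3)[C@@H]2[C@H]1O[Si](CC)(CC)CC | intermediate
22 | C10 alcohol (C10 OH cis to H9) | C1C[C@]2(C)[C@@H](O[Si](C)(C)C(C)(C)C)CC(C)=C[C@H](OC(=O)c3ccc(O[Si](C)(C)C(C)(C)C)cc3)[C@@H]2[C@H]1O | intermediate
23 | C10 ketone (hydroazul-6-en-10-one with C8 aroyloxy) | C1C[C@]2(C)[C@@H](O[Si](C)(C)C(C)(C)C)CC(C)=C[C@H](OC(=O)c3ccc(O[Si](C)(C)C(C)(C)C)cc3)[C@@H]2C1=O | intermediate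
24 | C1=C10 enol triflate | FC(F)(F)S(=O)(=O)OC1=CC[C@]2(C)[C@@H](O[Si](C)(C)C(C)(C)C)CC(C)=C[C@H](OC(=O)c3ccc(O[Si](C)(C)C(C)(C)C)cc3)[C@H]12 | intermediate
25 | 10-isopropyl hydroazula-1(10),6-diene (C8 aroyloxy, C4 OTBS) | CC(C)C1=CC[C@]2(C)[C@@H](O[Si](C)(C)C(C)(C)C)CC(C)=C[C@H](OC(=O)c3ccc(O[Si](C)(C)C(C)(C)C)cc3)[C@H]12 | intermediate
26 | C1,C10 cis-diol (C1 OH and C10 OH on the face of H9 and the C3 methyl; isopropyl on the other face) | O[C@H]1C[C@]2(C)[C@@H](O[Si](C)(C)C(C)(C)C)CC(C)=C[C@H](OC(=O)c3ccc(O[Si](C)(C)C(C)(C)C)cc3)[C@@H]2[C@]1(O)C(C)C | intermediate
27 | C1 acetate of 26 | CC(=O)O[C@H]1C[C@]2(C)[C@@H](O[Si](C)(C)C(C)(C)C)CC(C)=C[C@H](OC(=O)c3ccc(O[Si](C)(C)C(C)(C)C)cc3)[C@@H]2[C@]1(O)C(C)C | intermediate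
28 | CNP0146780.2: (1S,3S,4S,8S,9R,10R)-1-acetoxy-4,10-dihydroxy-8-(4-hydroxybenzoyloxy)-10-isopropyl-3,6-dimethylbicyclo[5.3.0]dec-6-ene in the numbering used here | CC(=O)O[C@H]1C[C@]2(C)[C@@H](O)CC(C)=C[C@H](OC(=O)c3ccc(O)cc3)[C@@H]2[C@]1(O)C(C)C | target

## Step count and least certain steps

Total: 21 steps. Longest linear sequence: 20 steps (steps 1 to 12 and 14 to 21); step 13 is a one-step side branch.

Step 10 (key step). The shift itself is well aligned. What is most likely to go wrong is what follows it: epimerisation at C9 (now α to the ketone) or E1cB loss of the C10 silyloxy group (β to the ketone) if alkoxide base remains. Fallback: the same C3 shift is run in the electrophilic manifold. Mesylate 13 is treated with Et3Al (or Et2AlCl) in CH2Cl2 at −78 °C, which makes the aluminium alkoxide and activates the sulfonate as a Lewis acid (organoaluminium-promoted pinacol-type rearrangement), so that no free base is present at any time. This sets out from 13 and returns at 14 without a new compound.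

Step 2. Poor facial selectivity is likely, because the only stereocontrol element is a remote methyl on a nearly flat dione enolate; a chair-like approach anti to the puckered C5 would even place the incoming chain cis to that methyl and so favour the unwanted trans-dimethyl isomer. Fallback: the order of the two C–C bond formations is reversed. Dione 1 is first added to enone 4 (water, rt) to give 5-methyl-2-(3-oxobutyl)cyclohexane-1,3-dione F1, and F1 is then C-methylated with 2 (K2CO3, acetone) to return at 5. The second electrophile should enter the same face in either order, so the methyl-last order should favour the cis-dimethyl isomer when the chain-last order does not. Competing O-methylation is the price.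

Step 12. Poor or reversed facial selectivity in hydride delivery to the flexible seven-membered enone is possible, since the C3 methyl is 1,3 to C8 on the convex face and ring A shields the concave face. Fallback: the epimer is used instead. Reduction of 16 under whichever conditions give it cleanly (the Luche outcome itself or LiBH(s-Bu)3) provides the C8-epimeric allylic alcohol F2. Mitsunobu esterification of F2 with acid 20 (PPh3, DIAD, toluene) inverts C8 and returns directly at 21, bypassing step 14.

Step 17. Enolisation toward C9, or enolate equilibration, would expel the C8 aroyloxy group from the β-acyloxy ketone by E1cB. Fallback: the ester is installed after the ring A alkene. Alcohol 17 is converted (NaH, 4-methoxybenzyl chloride, THF/DMF) into the C8 4-methoxybenzyl ether F3. Methanolysis with PPTS gives the C10 alcohol F4, and Dess–Martin oxidation gives the β-alkoxy ketone F5. Triflation as in step 17 gives the enol triflate F6, and Negishi coupling as in step 18 gives the isopropyl alkene F7. DDQ (CH2Cl2, pH 7 buffer) frees the C8 alcohol F8, and esterification of F8 with 20 (DCC, DMAP) returns at 25. This detour also keeps the allylic ester away from zerovalent palladium.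

Step 18. β-Hydride elimination and reinsertion at palladium would give the n-propyl or the reduced alkene, and the allylic ester may ionise slowly. Fallback: the three-carbon unit is introduced as an sp2 partner. Stille coupling of 24 with tributyl(isopropenyl)stannane (Pd(PPh3)4, LiCl, THF, 60 °C) gives the isopropenyl diene F9. Site-selective hydrogenation of its 1,1-disubstituted alkene (RhCl(PPh3)3, H2, benzene) returns at 25.

Step 19. Competing osmylation of the C6=C7 alkene is the most likely problem if the allylic ester does not deactivate it enough. Fallback: ring B is masked as an enone during the oxidation. Ester 25 is cleaved reductively (i-Bu2AlH, CH2Cl2, −78 °C) to the C8 alcohol F8. Dess–Martin oxidation gives the C6=C7 enone F10, whose electron-poor alkene is inert to OsO4, and Upjohn dihydroxylation then gives the ring A cis-diol F11. Acetylation at C1 gives F12, and Luche reduction gives the C8 alcohol F13. Esterification of F13 with 20 (DCC, DMAP; the tertiary alcohol does not react) returns at 27.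

## Further compounds

F0 | step 10 | none | none
F1 | step 2 | 5-methyl-2-(3-oxobutyl)cyclohexane-1,3-dione | CC(=O)CCC1C(=O)CC(C)CC1=O
F2 | step 12 | C8 epimer of 17 (C8 OH cis to H9) | C1C[C@]2(C)[C@@H](O[Si](C)(C)C(C)(C)C)CC(C)=C[C@@H](O)[C@@H]2[C@H]1O[Si](CC)(CC)CC
F3 | step 17 | C8 4-methoxybenzyl ether of 17 | C1C[C@]2(C)[C@@H](O[Si](C)(C)C(C)(C)C)CC(C)=C[C@H](OCc3ccc(OC)cc3)[C@@H]2[C@H]1O[Si](CC)(CC)CC
F4 | step 17 | C10 alcohol with C8 4-methoxybenzyl ether | C1C[C@]2(C)[C@@H](O[Si](C)(C)C(C)(C)C)CC(C)=C[C@H](OCc3ccc(OC)cc3)[C@@H]2[C@H]1O
F5 | step 17 | C10 ketone with C8 4-methoxybenzyl ether | C1C[C@]2(C)[C@@H](O[Si](C)(C)C(C)(C)C)CC(C)=C[C@H](OCc3ccc(OC)cc3)[C@@H]2C1=O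
F6 | step 17 | C1=C10 enol triflate with C8 4-methoxybenzyl ether | FC(F)(F)S(=O)(=O)OC1=CC[C@]2(C)[C@@H](O[Si](C)(C)C(C)(C)C)CC(C)=C[C@H](OCc3ccc(OC)cc3)[C@H]12
F7 | step 17 | 10-isopropyl C1=C10 alkene with C8 4-methoxybenzyl ether | CC(C)C1=CC[C@]2(C)[C@@H](O[Si](C)(C)C(C)(C)C)CC(C)=C[C@H](OCc3ccc(OC)cc3)[C@H]12
F8 | step 17 | 10-isopropyl C1=C10 alkene with free C8 hydroxyl | CC(C)C1=CC[C@]2(C)[C@@H](O[Si](C)(C)C(C)(C)C)CC(C)=C[C@H](O)[C@H]12
F9 | step 18 | 10-isopropenyl C1=C10 alkene (C8 aroyloxy, C4 OTBS) | CC(=C)C1=CC[C@]2(C)[C@@H](O[Si](C)(C)C(C)(C)C)CC(C)=C[C@H](OC(=O)c3ccc(O[Si](C)(C)C(C)(C)C)cc3)[C@H]12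
F10 | step 19 | 10-isopropyl hydroazula-1(10),6-dien-8-one | CC(C)C1=CC[C@]2(C)[C@@H](O[Si](C)(C)C(C)(C)C)CC(C)=CC(=O)[C@H]12
F11 | step 19 | C1,C10 cis-diol of the C6=C7 enone | O[C@H]1C[C@]2(C)[C@@H](O[Si](C)(C)C(C)(C)C)CC(C)=CC(=O)[C@@H]2[C@]1(O)C(C)C
F12 | step 19 | C1 acetate of F11 | CC(=O)O[C@H]1C[C@]2(C)[C@@H](O[Si](C)(C)C(C)(C)C)CC(C)=CC(=O)[C@@H]2[C@]1(O)C(C)C
F13 | step 19 | C8 allylic alcohol with C1 acetate and C10 hydroxyl | CC(=O)O[C@H]1C[C@]2(C)[C@@H](O[Si](C)(C)C(C)(C)C)CC(C)=C[C@H](O)[C@@H]2[C@]1(O)C(C)C
A1 | alternative 1 | cyclopentane keto aldehyde acetonide (C4 aldehyde on C3; 2-methylallyl ketone on C9) | CC1(C)O[C@H]2C[C@](C)(C=O)[C@H](C(=O)CC(C)=C)[C@]2(O1)C(C)C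
A2 | alternative 1 | 4-hydroxy-6-methylene hydroazulen-8-one acetonide | CC1(C)O[C@H]2C[C@]3(C)[C@@H](O)CC(=C)CC(=O)[C@@H]3[C@]2(O1)C(C)C
A3 | alternative 2 | cycloheptene keto aldehyde (CH2CHO on C3; isobutyryl on C9; C4 OTBS; C8 4-methoxybenzyl ether) | O=CC[C@]1(C)[C@@H](O[Si](C)(C)C(C)(C)C)CC(C)=C[C@H](OCc2ccc(OC)cc2)[C@@H]1C(=O)C(C)C
A4 | alternative 2 | ring A cis-1,2-diol (C4 OTBS; C8 4-methoxybenzyl ether) | O[C@H]1C[C@]2(C)[C@@H](O[Si](C)(C)C(C)(C)C)CC(C)=C[C@H](OCc3ccc(OC)cc3)[C@@H]2[C@]1(O)C(C)C
A5 | alternative 3 | tertiary α-chloro ketone tethered to a 2-silyloxy diene (acetonide of the C1,C10 diol) | CC(=O)C(C)(Cl)C[C@@H]1OC(C)(C)O[C@]1(C(C)C)/C=C(O[Si](C)(C)C(C)(C)C)/C=C/C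
A6 | alternative 3 | hydroazulen-4-one with C7=C8 silyl enol ether (acetonide) | CC1(C)O[C@H]2C[C@]3(C)C(=O)C[C@H](C)C=C(O[Si](C)(C)C(C)(C)C)[C@@H]3[C@]2(O1)C(C)C
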